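**Plan**

- Target read (labdane numbering: ring A = C1–C5/C10, ring B = C5–C10, exocyclic C8=C17, side chain C11–C16) as labd-8(17)-ene-15,18-dioic acid 18-methyl ester, 4R,5R,9S,10R,13S: trans-decalin, equatorial CO2Me at C4.
- Cuts: C15 acid ← silyl-protected alcohol; C8=C17 ← C8 ketone; ring B at C6–C7; C9–C10 by a [3,3] shift of an ester that loses its C6–O bond; ester bond between fragment 1 (ring A allylic alcohol) and fragment 2 (C8–C15 acid from (S)-citronellol).
- Forward: ring A is made first with quaternary C4; the side chain is attached as an ester and moved onto C10 by Ireland–Claisen rearrangement, which also creates the exocyclic C5=C6 methylene; C7 is added as a bromomethyl ketone; ring B is closed last.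
- Enabling feature: C7 lies α to C8, the carbon that carries the exocyclic methylene (a masked ketone), and C6 hangs on the ring-fusion carbon C5, which sits between the quaternary carbons C4 and C10. A C7 radical next to a C8 carbonyl therefore adds 6-endo to a C5=C6 methylene, 5-exo closure is blocked, and the C5 radical can only take up hydrogen.
- Stereochemistry: C13 from (S)-citronellol; C4 by auxiliary-controlled methylation; C10 by the Claisen shift on the face of the C4 ester; C5 by hydrogen-atom transfer anti to the two axial methyls; C9 by enolate geometry and equilibration next to the C8 ketone.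

Key step: step 15

Assumption: with the L-valine tert-butyl ester auxiliary in toluene/HMPA the methyl group is taken to enter on the face that gives (R)-5; if the chelate delivers the other face, the D-valine ester is used and nothing else changes.

**Step 1**
Reactants: 1 methyl 2-oxocyclohexane-1-carboxylate; 2 L-valine tert-butyl ester (free base from the commercial hydrochloride)
Product: 3 methyl 2-{[(2S)-1-tert-butoxy-3-methyl-1-oxobutan-2-yl]amino}cyclohex-1-ene-1-carboxylate
Conditions: BF3·OEt2 (cat.), PhH, reflux, Dean–Stark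
Reagents that add atoms: none
Why: Acid-catalysed condensation of a β-keto ester with a primary amine should give the conjugated, hydrogen-bonded enamino ester (vinylogous carbamate), which carries the chiral controller for step 2.

**Step 2**
Reactants: 3 enamino ester
Product: 5 methyl (1R)-1-methyl-2-oxocyclohexane-1-carboxylate, via imine 4 (not isolated)
Conditions: LiN(i-Pr)2, PhMe, HMPA, −78 °C; MeI, −78 → −20 °C; then 1 M HCl, 25 °C
Reagents that add atoms: iodomethane CI; water O
Why: Auxiliary-controlled alkylation of a chiral lithioenamine: lithium is chelated between nitrogen and the valine ester carbonyl, the isopropyl group shields one face, MeI should enter from the other to build quaternary C4 as (R), and acid hydrolysis of the imine returns the ketone and the auxiliary.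

**Step 3**
Reactants: 5 methyl (1R)-1-methyl-2-oxocyclohexane-1-carboxylate
Product: 6 methyl (1R)-1,3-dimethyl-2-oxocyclohexane-1-carboxylate (C3 epimers)
Conditions: LiN(i-Pr)2, THF, −78 °C; MeI, −78 → 0 °C
Reagents that add atoms: iodomethane CI
Why: Kinetic enolate alkylation: only the CH2 side of the ketone can enolise because C4 is quaternary, and the configuration of the new centre (future C10) is irrelevant since it becomes sp2 in step 4.

**Step 4**
Reactants: 6 methyl (1R)-1,3-dimethyl-2-oxocyclohexane-1-carboxylate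
Product: 7 methyl (1R)-1,3-dimethyl-2-[(trifluoromethanesulfonyl)oxy]cyclohex-2-ene-1-carboxylate
Conditions: KN(SiMe3)2, THF, −78 °C; PhNTf2, −78 → 0 °C
Reagents that add atoms: N-phenylbis(trifluoromethanesulfonimide) O=S(=O)(N(c1ccccc1)S(=O)(=O)C(F)(F)F)C(F)(F)F
Why: Enolate O-triflation: the single remaining α-hydrogen fixes the enol triflate as the tetrasubstituted C5=C10 isomer and C4 is untouched.

**Step 5**
Reactants: 7 enol triflate
Product: 8 methyl (1R)-2-formyl-1,3-dimethylcyclohex-2-ene-1-carboxylate
Conditions: Pd(PPh3)4 (cat.), LiCl, CO (1 atm), Bu3SnH (slow addition), THF, 50 °C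
Reagents that add atoms: carbon monoxide [C-]#[O+]
Why: Palladium-catalysed reductive carbonylation (formylation): oxidative addition of the enol triflate to zerovalent palladium, CO insertion and hydride transfer from tin should install C6 at the aldehyde level, as known for hindered cyclohexenyl triflates.

**Step 6**
Reactants: 8 enal
Product: 9 methyl (1R)-2-(hydroxymethyl)-1,3-dimethylcyclohex-2-ene-1-carboxylate
Conditions: NaBH4, CeCl3·7H2O, MeOH, −40 °C; cold pH 7 work-up
Reagents that add atoms: none
Why: Luche 1,2-reduction takes the aldehyde to the allylic alcohol and leaves the hindered ester alone; cold, neutral handling keeps the hydroxy ester from lactonising.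

**Step 7**
Reactants: 10 (S)-citronellol
Product: 11 tert-butyl{[(3S)-3,7-dimethyloct-6-en-1-yl]oxy}diphenylsilane
Conditions: t-BuPh2SiCl, imidazole, CH2Cl2, 25 °C
Reagents that add atoms: tert-butyl(chloro)diphenylsilane CC(C)(C)[Si](Cl)(c1ccccc1)c1ccccc1
Why: Silylation of the primary alcohol masks the future C15 acid as a non-enolisable group that should survive amide bases, HBr, radicals and ylides; the C13 centre comes from the chiral pool.

**Step 8**
Reactants: 11 silyl ether
Product: 13 (4S)-6-[(tert-butyldiphenylsilyl)oxy]-4-methylhexanal, via ozonide 12 (not isolated)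
Conditions: O3, CH2Cl2, −78 °C; PPh3, −78 → 25 °C
Reagents that add atoms: ozone [O-][O+]=O
Why: Ozonolysis with reductive work-up cleaves the trisubstituted alkene to the aldehyde whose carbonyl carbon becomes C9.

**Step 9**
Reactants: 13 aldehyde
Product: 14 tert-butyl{[(3S)-3-methylhept-6-en-1-yl]oxy}diphenylsilane
Conditions: Ph3PCH3Br, KN(SiMe3)2, THF, 0 → 25 °C
Reagents that add atoms: methyltriphenylphosphonium bromide C[P+](c1ccccc1)(c1ccccc1)c1ccccc1.[Br-]
Why: Wittig methylenation adds the carbon that becomes C8.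

**Step 10**
Reactants: 14 terminal alkene
Product: 16 (5S)-7-[(tert-butyldiphenylsilyl)oxy]-5-methylheptan-1-ol, via alkylborane 15 (not isolated)
Conditions: 9-BBN-H, THF, 0 → 25 °C; then NaOH, H2O2, 0 °C
Reagents that add atoms: hydrogen peroxide OO
Why: Anti-Markovnikov hydroboration–oxidation places oxygen on the terminal carbon (C8).

**Step 11**
Reactants: 16 primary alcohol
Product: 18 (5S)-7-[(tert-butyldiphenylsilyl)oxy]-5-methylheptanoic acid, via aldehyde 17 (not isolated)
Conditions: TEMPO (cat.), PhI(OAc)2, MeCN/H2O, 25 °C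
Reagents that add atoms: water O
Why: Oxoammonium oxidation in aqueous acetonitrile takes the primary alcohol through the aldehyde hydrate to the acid and tolerates the silyl ether.

**Step 12**
Reactants: 9 allylic alcohol (fragment 1); 18 acid (fragment 2)
Product: 19 [(6R)-6-(methoxycarbonyl)-2,6-dimethylcyclohex-1-en-1-yl]methyl (5S)-7-[(tert-butyldiphenylsilyl)oxy]-5-methylheptanoate
Conditions: EDC·HCl, DMAP, CH2Cl2, 0 → 25 °C
Reagents that add atoms: none
Why: Steglich-type carbodiimide esterification joins the fragments under mild conditions and caps the allylic oxygen before it can attack the C4 ester.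

**Step 13**
Reactants: 19 allylic ester
Product: 22 (2R,5S)-7-[(tert-butyldiphenylsilyl)oxy]-2-[(1R,3R)-3-(methoxycarbonyl)-1,3-dimethyl-2-methylidenecyclohexyl]-5-methylheptanoic acid, via silyl ketene acetal 20 (not isolated), via silyl ester 21 (not isolated)
Conditions: LiN(i-Pr)2, THF/DMPU, −78 °C; Me3SiCl, Et3N; −78 → 65 °C; then 1 M HCl
Reagents that add atoms: none
Why: Ireland–Claisen rearrangement: a chair-like [3,3] shift of 20 joins C9 to C10 and moves the ring double bond out to C5=C6; the new bond must form axially at C10 and is expected on the face where its syn-axial partner at C4 is the slim, planar ester and not the methyl group (C9 cis to CO2Me), while the enolate formed in THF/DMPU (chain cis to OSiMe3, equatorial in the chair) gives the C9 configuration drawn, a centre that step 15 can still correct.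

**Step 14**
Reactants: 22 acid
Product: 25 methyl (1R,3R)-3-[(3R,6S)-1-bromo-8-[(tert-butyldiphenylsilyl)oxy]-6-methyl-2-oxooctan-3-yl]-1,3-dimethyl-2-methylidenecyclohexane-1-carboxylate, via acid chloride 23 (not isolated), via diazoketone 24 (not isolated)
Conditions: (COCl)2, DMF (cat.), CH2Cl2, 0 → 25 °C; CH2N2, Et2O, 0 °C; then 48% HBr, Et2O, 0 °C
Reagents that add atoms: diazomethane C=[N+]=[N-]; hydrogen bromide Br
Why: Acylation of diazomethane by the acid chloride followed by protonation of the diazo carbon and bromide displacement of N2 (Nierenstein-type sequence) adds C7 as a bromomethyl ketone far faster than HBr can touch the hindered methylene or the silyl ether.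

**Step 15**
Reactants: 25 bromomethyl ketone
Product: 26 methyl (1R,4aS,5R,8aR)-5-{(3S)-5-[(tert-butyldiphenylsilyl)oxy]-3-methylpentyl}-1,4a-dimethyl-6-oxodecahydronaphthalene-1-carboxylate
Conditions: (Me3Si)3SiH, AIBN, t-C12H25SH (cat.), PhMe (5 mM), 90 °C, slow addition; then NaOMe, MeOH, 25 °C
Reagents that add atoms: none
Why: (Me3Si)3Si• abstracts bromine from 25 to give the electrophilic α-keto radical at C7, which adds to the unsubstituted terminus C6 of the electron-rich C5=C6 methylene, forming the C6–C7 bond and a tertiary radical at C5 that is reduced by hydrogen-atom transfer from the thiol (regenerated by the silane). The closest known reaction type is the reductive 6-endo cyclisation of α-halo ketone-derived radicals onto 1,1-disubstituted alkenes under tin or silicon hydride conditions with thiol polarity-reversal catalysis. Ring B closes in the 6-endo-trig mode; the 5-exo alternative would need bond formation at C5, a fully substituted carbon between the quaternary C4 and C10, and is also disfavoured for radicals whose carbonyl lies inside the forming ring. C5 is set by the substrate: the β face of the C5 radical is covered by the axial C10 methyl and the axial C4 methyl, so hydrogen should arrive from the α face and make the ring fusion trans, and C9, now α to a ring ketone, is brought to (or kept in) the equatorial, natural configuration by the NaOMe treatment. The step needs cyclisation to outrun reduction of the first radical; this is secured by keeping the silane dilute and by the polarity mismatch between the electrophilic α-keto radical and the thiol, which is by contrast a matched, small donor for the nucleophilic C5 radical.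

**Step 16**
Reactants: 26 ketone
Product: 27 methyl (1R,4aR,5S,8aR)-5-{(3S)-5-[(tert-butyldiphenylsilyl)oxy]-3-methylpentyl}-1,4a-dimethyl-6-methylidenedecahydronaphthalene-1-carboxylate
Conditions: Ph3PCH3Br, KOt-Bu, PhMe, 80 °C
Reagents that add atoms: methyltriphenylphosphonium bromide C[P+](c1ccccc1)(c1ccccc1)c1ccccc1.[Br-]
Why: Wittig methylenation of the C8 ketone installs C17; C9 already has its thermodynamic configuration so the basic ylide cannot erode it, and the hindered C4 ester is inert.

**Step 17**
Reactants: 27 silyl ether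
Product: 28 methyl (1R,4aR,5S,8aR)-5-[(3S)-5-hydroxy-3-methylpentyl]-1,4a-dimethyl-6-methylidenedecahydronaphthalene-1-carboxylate
Conditions: Bu4NF, THF, 25 °C
Reagents that add atoms: none
Why: Fluoride-mediated desilylation frees the C15 alcohol without touching the ester or the exocyclic alkene.

**Step 18**
Reactants: 28 primary alcohol
Product: 30 (3S)-5-[(1S,4aR,5R,8aR)-5-(methoxycarbonyl)-5,8a-dimethyl-2-methylidenedecahydronaphthalen-1-yl]-3-methylpentanoic acid (CNP0135192.1), via aldehyde 29 (not isolated)
Conditions: TEMPO (cat.), PhI(OAc)2, MeCN/pH 7 buffer, 25 °C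
Reagents that add atoms: water O
Why: Oxoammonium oxidation of the primary alcohol through the aldehyde hydrate gives the C15 acid under near-neutral conditions that should not isomerise the 8(17)-alkene or cleave the C18 methyl ester.

**Compound list**

1 | methyl 2-oxocyclohexane-1-carboxylate | COC(=O)C1CCCCC1=O | starting material
2 | L-valine tert-butyl ester, tert-butyl (2S)-2-amino-3-methylbutanoate | CC(C)[C@H](N)C(=O)OC(C)(C)C | starting material
3 | methyl 2-{[(2S)-1-tert-butoxy-3-methyl-1-oxobutan-2-yl]amino}cyclohex-1-ene-1-carboxylate | COC(=O)C1=C(N[C@@H](C(C)C)C(=O)OC(C)(C)C)CCCC1 | intermediate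
4 | methyl (1R)-2-{[(2S)-1-tert-butoxy-3-methyl-1-oxobutan-2-yl]imino}-1-methylcyclohexane-1-carboxylate | COC(=O)[C@]1(C)CCCCC1=N[C@@H](C(C)C)C(=O)OC(C)(C)C | intermediate (not isolated)
5 | methyl (1R)-1-methyl-2-oxocyclohexane-1-carboxylate | COC(=O)[C@]1(C)CCCCC1=O | intermediate
6 | methyl (1R)-1,3-dimethyl-2-oxocyclohexane-1-carboxylate (C3 epimers, centre left undefined) | COC(=O)[C@]1(C)CCCC(C)C1=O | intermediate
7 | methyl (1R)-1,3-dimethyl-2-[(trifluoromethanesulfonyl)oxy]cyclohex-2-ene-1-carboxylate | COC(=O)[C@]1(C)CCCC(C)=C1OS(=O)(=O)C(F)(F)F | intermediate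
8 | methyl (1R)-2-formyl-1,3-dimethylcyclohex-2-ene-1-carboxylate | COC(=O)[C@]1(C)CCCC(C)=C1C=O | intermediate
9 | methyl (1R)-2-(hydroxymethyl)-1,3-dimethylcyclohex-2-ene-1-carboxylate | COC(=O)[C@]1(C)CCCC(C)=C1CO | intermediate
10 | (S)-citronellol, (3S)-3,7-dimethyloct-6-en-1-ol | CC(C)=CCC[C@H](C)CCO | starting material
11 | tert-butyl{[(3S)-3,7-dimethyloct-6-en-1-yl]oxy}diphenylsilane | CC(C)=CCC[C@H](C)CCO[Si](c1ccccc1)(c1ccccc1)C(C)(C)C | intermediate
12 | 3-{(3S)-5-[(tert-butyldiphenylsilyl)oxy]-3-methylpentyl}-5,5-dimethyl-1,2,4-trioxolane (ring carbon undefined) | CC1(C)OOC(CC[C@H](C)CCO[Si](c2ccccc2)(c2ccccc2)C(C)(C)C)O1 | intermediate (not isolated)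
13 | (4S)-6-[(tert-butyldiphenylsilyl)oxy]-4-methylhexanal | O=CCC[C@H](C)CCO[Si](c1ccccc1)(c1ccccc1)C(C)(C)C | intermediate
14 | tert-butyl{[(3S)-3-methylhept-6-en-1-yl]oxy}diphenylsilane | C=CCC[C@H](C)CCO[Si](c1ccccc1)(c1ccccc1)C(C)(C)C | intermediate
15 | 9-{(5S)-7-[(tert-butyldiphenylsilyl)oxy]-5-methylheptyl}-9-borabicyclo[3.3.1]nonane | C(CCC[C@H](C)CCO[Si](c1ccccc1)(c1ccccc1)C(C)(C)C)B1C2CCCC1CCC2 | intermediate (not isolated)
16 | (5S)-7-[(tert-butyldiphenylsilyl)oxy]-5-methylheptan-1-ol | OCCCC[C@H](C)CCO[Si](c1ccccc1)(c1ccccc1)C(C)(C)C | intermediate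
17 | (5S)-7-[(tert-butyldiphenylsilyl)oxy]-5-methylheptanal | O=CCCC[C@H](C)CCO[Si](c1ccccc1)(c1ccccc1)C(C)(C)C | intermediate (not isolated)
18 | (5S)-7-[(tert-butyldiphenylsilyl)oxy]-5-methylheptanoic acid | OC(=O)CCC[C@H](C)CCO[Si](c1ccccc1)(c1ccccc1)C(C)(C)C | intermediate
19 | [(6R)-6-(methoxycarbonyl)-2,6-dimethylcyclohex-1-en-1-yl]methyl (5S)-7-[(tert-butyldiphenylsilyl)oxy]-5-methylheptanoate | COC(=O)[C@]1(C)CCCC(C)=C1COC(=O)CCC[C@H](C)CCO[Si](c1ccccc1)(c1ccccc1)C(C)(C)C | intermediate
20 | methyl (1R)-2-({[(5S)-7-[(tert-butyldiphenylsilyl)oxy]-5-methyl-1-[(trimethylsilyl)oxy]hept-1-en-1-yl]oxy}methyl)-1,3-dimethylcyclohex-2-ene-1-carboxylate (chain cis to OSiMe3) | COC(=O)[C@]1(C)CCCC(C)=C1CO/C(O[Si](C)(C)C)=C/CC[C@H](C)CCO[Si](c1ccccc1)(c1ccccc1)C(C)(C)C | intermediate (not isolated)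
21 | trimethylsilyl (2R,5S)-7-[(tert-butyldiphenylsilyl)oxy]-2-[(1R,3R)-3-(methoxycarbonyl)-1,3-dimethyl-2-methylidenecyclohexyl]-5-methylheptanoate | C=C1[C@](C)(C(=O)OC)CCC[C@]1(C)[C@H](C(=O)O[Si](C)(C)C)CC[C@H](C)CCO[Si](c1ccccc1)(c1ccccc1)C(C)(C)C | intermediate (not isolated)
22 | (2R,5S)-7-[(tert-butyldiphenylsilyl)oxy]-2-[(1R,3R)-3-(methoxycarbonyl)-1,3-dimethyl-2-methylidenecyclohexyl]-5-methylheptanoic acid | C=C1[C@](C)(C(=O)OC)CCC[C@]1(C)[C@H](C(=O)O)CC[C@H](C)CCO[Si](c1ccccc1)(c1ccccc1)C(C)(C)C | intermediate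
23 | (2R,5S)-7-[(tert-butyldiphenylsilyl)oxy]-2-[(1R,3R)-3-(methoxycarbonyl)-1,3-dimethyl-2-methylidenecyclohexyl]-5-methylheptanoyl chloride | C=C1[C@](C)(C(=O)OC)CCC[C@]1(C)[C@H](C(=O)Cl)CC[C@H](C)CCO[Si](c1ccccc1)(c1ccccc1)C(C)(C)C | intermediate (not isolated)
24 | methyl (1R,3R)-3-[(3R,6S)-8-[(tert-butyldiphenylsilyl)oxy]-1-diazo-6-methyl-2-oxooctan-3-yl]-1,3-dimethyl-2-methylidenecyclohexane-1-carboxylate | C=C1[C@](C)(C(=O)OC)CCC[C@]1(C)[C@H](C(=O)C=[N+]=[N-])CC[C@H](C)CCO[Si](c1ccccc1)(c1ccccc1)C(C)(C)C | intermediate (not isolated)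
25 | methyl (1R,3R)-3-[(3R,6S)-1-bromo-8-[(tert-butyldiphenylsilyl)oxy]-6-methyl-2-oxooctan-3-yl]-1,3-dimethyl-2-methylidenecyclohexane-1-carboxylate | C=C1[C@](C)(C(=O)OC)CCC[C@]1(C)[C@H](C(=O)CBr)CC[C@H](C)CCO[Si](c1ccccc1)(c1ccccc1)C(C)(C)C | intermediate
26 | methyl (1R,4aS,5R,8aR)-5-{(3S)-5-[(tert-butyldiphenylsilyl)oxy]-3-methylpentyl}-1,4a-dimethyl-6-oxodecahydronaphthalene-1-carboxylate (trans-fused 8-oxo-17-norlabdane) | O=C1CC[C@@H]2[C@](C)(CCC[C@@]2(C)C(=O)OC)[C@H]1CC[C@H](C)CCO[Si](c1ccccc1)(c1ccccc1)C(C)(C)C | intermediate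
27 | methyl (1R,4aR,5S,8aR)-5-{(3S)-5-[(tert-butyldiphenylsilyl)oxy]-3-methylpentyl}-1,4a-dimethyl-6-methylidenedecahydronaphthalene-1-carboxylate | C=C1CC[C@@H]2[C@](C)(CCC[C@@]2(C)C(=O)OC)[C@H]1CC[C@H](C)CCO[Si](c1ccccc1)(c1ccccc1)C(C)(C)C | intermediate
28 | methyl (1R,4aR,5S,8aR)-5-[(3S)-5-hydroxy-3-methylpentyl]-1,4a-dimethyl-6-methylidenedecahydronaphthalene-1-carboxylate | C=C1CC[C@@H]2[C@](C)(CCC[C@@]2(C)C(=O)OC)[C@H]1CC[C@H](C)CCO | intermediate
29 | methyl (1R,4aR,5S,8aR)-1,4a-dimethyl-6-methylidene-5-[(3S)-3-methyl-5-oxopentyl]decahydronaphthalene-1-carboxylate | C=C1CC[C@@H]2[C@](C)(CCC[C@@]2(C)C(=O)OC)[C@H]1CC[C@H](C)CC=O | intermediate (not isolated)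
30 | (3S)-5-[(1S,4aR,5R,8aR)-5-(methoxycarbonyl)-5,8a-dimethyl-2-methylidenedecahydronaphthalen-1-yl]-3-methylpentanoic acid (CNP0135192.1) | C=C1CC[C@@H]2[C@](C)(CCC[C@@]2(C)C(=O)OC)[C@H]1CC[C@H](C)CC(=O)O | target

**Step count and risks**

Total steps: 18. Longest linear sequence: 13 steps (steps 1–6, then 12–18); fragment 2 takes steps 7–11.

Most likely to fail:

1. Step 13. The facial bias at C10 rests only on the size difference between methyl and CO2Me at C4, and the shift is slow at a fully substituted alkene terminus, so attack on the wrong ring face may compete. The fallback sets out from 19 and replaces substrate control by reagent control. The ester is enolised with trans-2-bromo-4,5-diphenyl-1,3-bis(4-methylphenylsulfonyl)-1,3,2-diazaborolidine and i-Pr2NEt in CH2Cl2 at −78 °C to the chiral boron ketene acetal F1. On warming this should rearrange to the boron carboxylate F2, and aqueous work-up releases acid 22, where the route is rejoined. The enantiomer of the boron ligand that reinforces attack on the ester face is the one to use.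

2. Step 15. The α-keto radical may take up hydrogen before it cyclises (plain debromination), and hydrogen delivery to the C5 radical may not be fully face-selective. The fallback sets out from 25 and separates ring closure from the setting of C5. Bromine atom-transfer cyclisation without any hydride (CuBr, tris(2-pyridylmethyl)amine, 1,2-dichloroethane, 80 °C) should give the tertiary 5-bromo ketone F3. DBU then eliminates it in the same flask to the Δ5 olefin, methyl 15-[(tert-butyldiphenylsilyl)oxy]-8-oxo-17-norlabd-5-en-18-oate F4. Hydrogen-atom-transfer hydrogenation (Mn(dpm)3, PhSiH3, t-BuOOH, i-PrOH, 25 °C), a method known to give trans-fused decalins from such olefins, followed by NaOMe/MeOH, returns to 26.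

3. Step 6. The free allylic alcohol (or its alkoxide) may attack the neighbouring C4 methyl ester and close a γ-lactone, destroying both the alcohol and the ester. The fallback sets out from 8 and never liberates the alcohol. The aldehyde is reduced with i-Bu2AlH in CH2Cl2 at −78 °C, and the aluminium alkoxide is acylated in the same flask with (5S)-7-[(tert-butyldiphenylsilyl)oxy]-5-methylheptanoyl chloride F5 (from 18 and (COCl)2), pyridine and DMAP, −78 → 0 °C. This gives ester 19 directly, where the route is rejoined.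

**Further compounds**

F1 | step 13 | boron ketene acetal of 19 with the trans-4,5-diphenyl-1,3-ditosyl-1,3,2-diazaborolidin-2-yl group on the enolate oxygen (structures F1 and F2 do not show the hand of the boron ligand) | COC(=O)[C@]1(C)CCCC(C)=C1CO/C(OB2N(S(=O)(=O)c3ccc(C)cc3)C(c3ccccc3)C(c3ccccc3)N2S(=O)(=O)c2ccc(C)cc2)=C/CC[C@H](C)CCO[Si](c1ccccc1)(c1ccccc1)C(C)(C)C
F2 | step 13 | trans-4,5-diphenyl-1,3-ditosyl-1,3,2-diazaborolidin-2-yl ester of acid 22 | C=C1[C@](C)(C(=O)OC)CCC[C@]1(C)[C@H](C(=O)OB1N(S(=O)(=O)c2ccc(C)cc2)C(c2ccccc2)C(c2ccccc2)N1S(=O)(=O)c1ccc(C)cc1)CC[C@H](C)CCO[Si](c1ccccc1)(c1ccccc1)C(C)(C)C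
F3 | step 15 | methyl 5α-bromo-15-[(tert-butyldiphenylsilyl)oxy]-8-oxo-17-norlabdan-18-oate (not isolated) | O=C1CC[C@]2(Br)[C@](C)(CCC[C@@]2(C)C(=O)OC)[C@H]1CC[C@H](C)CCO[Si](c1ccccc1)(c1ccccc1)C(C)(C)C
F4 | step 15 | methyl 15-[(tert-butyldiphenylsilyl)oxy]-8-oxo-17-norlabd-5-en-18-oate | O=C1CC=C2[C@](C)(CCC[C@@]2(C)C(=O)OC)[C@H]1CC[C@H](C)CCO[Si](c1ccccc1)(c1ccccc1)C(C)(C)C
F5 | step 6 | (5S)-7-[(tert-butyldiphenylsilyl)oxy]-5-methylheptanoyl chloride | ClC(=O)CCC[C@H](C)CCO[Si](c1ccccc1)(c1ccccc1)C(C)(C)C
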